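## Retrosynthetic overview

- The last step removes two B-ring MOM ethers. The only ring formed in the route is the chroman C-ring, closed at O1–C2 by intramolecular Mitsunobu etherification of a 2-aryl-3-(2-hydroxyaryl)propan-1-ol; both benzene rings are bought.
- C3 and the C3–C4 bond come from an Evans alkylation of a B-ring arylacetyl (R)-4-benzyloxazolidinone with an A-ring benzyl bromide, followed by LiBH4 cleavage.
- The A-ring bromide comes from 2,4,6-trihydroxybenzaldehyde. The prenyl group is placed by O-allylation, Claisen rearrangement (only one free ortho position) and cross-metathesis, and the same oxygen then becomes the 5-OMe.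
- The B-ring acid comes from resorcinol bis-MOM ether by two directed ortho-lithiations (prenyl between the OMOM groups, then ethylene oxide) and oxidation.
- Protecting groups: TBS on the A ring (fluoride) and MOM on the B ring (acid), so that only the A-ring phenols are free at ring closure.

Assumption: simple reagents (TBSCl, MOMCl, prenyl bromide, ethylene oxide and the like) are treated as reagents and not numbered. Abbreviations: prenyl = 3-methylbut-2-en-1-yl; TBS = tert-butyldimethylsilyl; MOM = methoxymethyl.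

## Route

### A-ring fragment

**Step 1**
Reactants: 1, 2,4,6-trihydroxybenzaldehyde
Product: 2, 2-hydroxy-4,6-bis(TBS-oxy)benzaldehyde
Conditions: TBSCl (2.1 equiv), imidazole, DMF, 0 °C
Reagents that add atoms: TBSCl, CC(C)(C)[Si](C)(C)Cl
Why: Chemoselective silylation takes the para-OH and one ortho-OH, while the remaining ortho-OH is held in a hydrogen bond to the aldehyde and is left free.

**Step 2**
Reactants: 2, 2-hydroxy-4,6-bis(TBS-oxy)benzaldehyde
Product: 3, 2-(allyloxy)-4,6-bis(TBS-oxy)benzaldehyde
Conditions: allyl alcohol, PPh3, DIAD, THF, 0 °C to rt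
Reagents that add atoms: allyl alcohol, C=CCO
Why: Mitsunobu etherification alkylates the acidic chelated phenol under neutral conditions that do not cleave aryl silyl ethers.

**Step 3**
Reactants: 3, 2-(allyloxy)-4,6-bis(TBS-oxy)benzaldehyde
Product: 4, 3-allyl-2-hydroxy-4,6-bis(TBS-oxy)benzaldehyde
Conditions: PhNEt2, 190 °C, sealed tube
Reagents that add atoms: none
Why: Aromatic Claisen [3,3] rearrangement can only deliver the allyl group to C3, because the other ortho position carries the formyl group.

**Step 4**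
Reactants: 4, 3-allyl-2-hydroxy-4,6-bis(TBS-oxy)benzaldehyde
Product: 5, 3-allyl-2-methoxy-4,6-bis(TBS-oxy)benzaldehyde
Conditions: MeOH, PPh3, DIAD, THF, 0 °C to rt
Reagents that add atoms: methanol, CO
Why: Mitsunobu O-methylation of the hindered chelated phenol fixes the future 5-OMe without base that could cause silyl loss or migration.

**Step 5**
Reactants: 5, 3-allyl-2-methoxy-4,6-bis(TBS-oxy)benzaldehyde
Product: 6, 2-methoxy-3-prenyl-4,6-bis(TBS-oxy)benzaldehyde
Conditions: Grubbs II (5 mol%), 2-methyl-2-butene (excess), CH2Cl2, 40 °C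
Reagents that add atoms: 2-methyl-2-butene, CC=C(C)C
Why: Olefin cross-metathesis of the terminal allyl group with 2-methyl-2-butene gives the prenyl group and releases propene.

**Step 6**
Reactants: 6, 2-methoxy-3-prenyl-4,6-bis(TBS-oxy)benzaldehyde
Product: 7, [2-methoxy-3-prenyl-4,6-bis(TBS-oxy)phenyl]methanol
Conditions: NaBH4, THF/MeOH, 0 °C
Reagents that add atoms: none
Why: Borohydride reduction of the aldehyde is fast at 0 °C and leaves the alkene and silyl ethers untouched.

**Step 7**
Reactants: 7, [2-methoxy-3-prenyl-4,6-bis(TBS-oxy)phenyl]methanol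
Product: 8, 2-methoxy-3-prenyl-4,6-bis(TBS-oxy)benzyl bromide
Conditions: PBr3, pyridine (cat.), Et2O, −20 to 0 °C; cold NaHCO3 wash, used crude at once
Reagents that add atoms: phosphorus tribromide, BrP(Br)Br
Why: Bromination of the activated benzylic alcohol is rapid at low temperature, and the labile electron-rich bromide is carried forward without purification.

### B-ring fragment

**Step 8**
Reactants: 9, resorcinol
Product: 10, 1,3-bis(methoxymethoxy)benzene
Conditions: MOMCl, i-Pr2NEt, CH2Cl2, 0 °C to rt
Reagents that add atoms: MOMCl, COCCl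
Why: Acetal protection of both phenols installs the groups that direct both lithiations.

**Step 9**
Reactants: 10, 1,3-bis(methoxymethoxy)benzene
Product: 11, 1,3-bis(methoxymethoxy)-2-prenylbenzene
Conditions: n-BuLi, THF, 0 °C; CuI (cat.), prenyl bromide, −78 °C to rt
Reagents that add atoms: prenyl bromide, CC(C)=CCBr
Why: Directed ortho-metalation occurs at C2 between the two OMOM groups, and the copper-assisted aryl anion is alkylated by prenyl bromide at the primary carbon.

**Step 10**
Reactants: 11, 1,3-bis(methoxymethoxy)-2-prenylbenzene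
Product: 12, 2-[2,4-bis(methoxymethoxy)-3-prenylphenyl]ethanol
Conditions: n-BuLi, TMEDA, Et2O, 0 °C; ethylene oxide, −78 °C to rt
Reagents that add atoms: ethylene oxide, C1CO1
Why: A second directed ortho-metalation next to an OMOM group (C4, the only activated ring position left) is followed by epoxide opening to give the two-carbon chain.

**Step 11**
Reactants: 12, 2-[2,4-bis(methoxymethoxy)-3-prenylphenyl]ethanol
Product: 13, 2-[2,4-bis(methoxymethoxy)-3-prenylphenyl]acetic acid
Conditions: TEMPO (cat.), PhI(OAc)2, MeCN/H2O (pH 7 buffer), rt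
Reagents that add atoms: water, O
Why: Oxoammonium (TEMPO/BAIB) oxidation takes the primary alcohol to the acid via the aldehyde hydrate and tolerates the prenyl alkene and MOM acetals.

**Step 12**
Reactants: 13, 2-[2,4-bis(methoxymethoxy)-3-prenylphenyl]acetic acid; 14, (R)-4-benzyloxazolidin-2-one
Product: 15, (R)-4-benzyl-3-{[2,4-bis(methoxymethoxy)-3-prenylphenyl]acetyl}oxazolidin-2-one
Conditions: PivCl, Et3N, THF, −20 °C; then 14, LiCl, rt
Reagents that add atoms: none
Why: N-acylation of the auxiliary through the mixed pivalic anhydride avoids strong base.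

### Coupling and endgame

**Step 13**
Reactants: 15, the B-ring arylacetyl oxazolidinone; 8, the A-ring benzyl bromide
Product: 16, (R)-4-benzyl-3-[(2R)-2-[2,4-bis(methoxymethoxy)-3-prenylphenyl]-3-[2-methoxy-3-prenyl-4,6-bis(TBS-oxy)phenyl]propanoyl]oxazolidin-2-one
Conditions: NaHMDS, THF, −78 °C; then 8, −78 to −40 °C
Reagents that add atoms: none
Why: Evans asymmetric alkylation, in which the chelated Z-sodium enolate is benzylated on the face opposite the auxiliary benzyl group, sets the (R) centre (future C3); the minor diastereomer is removed by chromatography.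

**Step 14**
Reactants: 16, the alkylated imide
Product: 17, (2R)-2-[2,4-bis(methoxymethoxy)-3-prenylphenyl]-3-[2-methoxy-3-prenyl-4,6-bis(TBS-oxy)phenyl]propan-1-ol
Conditions: LiBH4, H2O (1 equiv), Et2O, 0 °C
Reagents that add atoms: none
Why: Reductive cleavage of the imide gives the primary alcohol and recovered auxiliary under conditions too mild to epimerise the alpha-aryl centre.

**Step 15**
Reactants: 17, the bis-TBS alcohol
Product: 18, 4-[(2R)-2-[2,4-bis(methoxymethoxy)-3-prenylphenyl]-3-hydroxypropyl]-5-methoxy-6-prenylbenzene-1,3-diol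
Conditions: TBAF, THF, 0 °C, under argon
Reagents that add atoms: none
Why: Fluoride desilylation frees both A-ring phenols, while the B-ring MOM ethers are inert to fluoride.

**Step 16**
Reactants: 18, the A-ring diphenol alcohol
Product: 19, (3R)-3-[2,4-bis(methoxymethoxy)-3-prenylphenyl]-5-methoxy-6-prenylchroman-7-ol
Conditions: PPh3, DIAD, THF (0.01 M), 0 °C to rt
Reagents that add atoms: none
Why: Intramolecular Mitsunobu etherification closes the six-membered ring through the only phenol ortho to the side chain, and the stereocentre is untouched because the displacement is at the adjacent primary carbon.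

**Step 17**
Reactants: 19, the 2',4'-di-O-MOM isoflavan
Product: 20, licoricidin, (3R)-3-(2,4-dihydroxy-3-prenylphenyl)-5-methoxy-6-prenylchroman-7-ol
Conditions: 3 M aq HCl, MeOH, 40 °C, stopped at full conversion
Reagents that add atoms: none
Why: Mild acetal hydrolysis removes both MOM groups under conditions that should leave ortho-prenyl phenols uncyclised.

## Compound list

1 | 2,4,6-trihydroxybenzaldehyde | O=Cc1c(O)cc(O)cc1O | starting material
2 | 2-hydroxy-4,6-bis(TBS-oxy)benzaldehyde | O=Cc1c(O)cc(O[Si](C)(C)C(C)(C)C)cc1O[Si](C)(C)C(C)(C)C | intermediate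
3 | 2-(allyloxy)-4,6-bis(TBS-oxy)benzaldehyde | O=Cc1c(OCC=C)cc(O[Si](C)(C)C(C)(C)C)cc1O[Si](C)(C)C(C)(C)C | intermediate
4 | 3-allyl-2-hydroxy-4,6-bis(TBS-oxy)benzaldehyde | O=Cc1c(O)c(CC=C)c(O[Si](C)(C)C(C)(C)C)cc1O[Si](C)(C)C(C)(C)C | intermediate
5 | 3-allyl-2-methoxy-4,6-bis(TBS-oxy)benzaldehyde | COc1c(CC=C)c(O[Si](C)(C)C(C)(C)C)cc(O[Si](C)(C)C(C)(C)C)c1C=O | intermediate
6 | 2-methoxy-3-prenyl-4,6-bis(TBS-oxy)benzaldehyde | COc1c(CC=C(C)C)c(O[Si](C)(C)C(C)(C)C)cc(O[Si](C)(C)C(C)(C)C)c1C=O | intermediate
7 | [2-methoxy-3-prenyl-4,6-bis(TBS-oxy)phenyl]methanol | COc1c(CC=C(C)C)c(O[Si](C)(C)C(C)(C)C)cc(O[Si](C)(C)C(C)(C)C)c1CO | intermediate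
8 | 2-methoxy-3-prenyl-4,6-bis(TBS-oxy)benzyl bromide | COc1c(CC=C(C)C)c(O[Si](C)(C)C(C)(C)C)cc(O[Si](C)(C)C(C)(C)C)c1CBr | intermediate
9 | resorcinol | Oc1cccc(O)c1 | starting material
10 | 1,3-bis(methoxymethoxy)benzene | COCOc1cccc(OCOC)c1 | intermediate
11 | 1,3-bis(methoxymethoxy)-2-prenylbenzene | COCOc1cccc(OCOC)c1CC=C(C)C | intermediate
12 | 2-[2,4-bis(methoxymethoxy)-3-prenylphenyl]ethanol | COCOc1ccc(CCO)c(OCOC)c1CC=C(C)C | intermediate
13 | 2-[2,4-bis(methoxymethoxy)-3-prenylphenyl]acetic acid | COCOc1ccc(CC(=O)O)c(OCOC)c1CC=C(C)C | intermediate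
14 | (R)-4-benzyloxazolidin-2-one | O=C1N[C@H](Cc2ccccc2)CO1 | starting material
15 | (R)-4-benzyl-3-{[2,4-bis(methoxymethoxy)-3-prenylphenyl]acetyl}oxazolidin-2-one | COCOc1ccc(CC(=O)N2C(=O)OC[C@H]2Cc2ccccc2)c(OCOC)c1CC=C(C)C | intermediate
16 | (R)-4-benzyl-3-[(2R)-2-(B-aryl)-3-(A-aryl)propanoyl]oxazolidin-2-one (alkylated imide) | COc1c(CC=C(C)C)c(O[Si](C)(C)C(C)(C)C)cc(O[Si](C)(C)C(C)(C)C)c1C[C@H](c1ccc(OCOC)c(CC=C(C)C)c1OCOC)C(=O)N1C(=O)OC[C@H]1Cc1ccccc1 | intermediate
17 | (2R)-2-[2,4-bis(methoxymethoxy)-3-prenylphenyl]-3-[2-methoxy-3-prenyl-4,6-bis(TBS-oxy)phenyl]propan-1-ol | COc1c(CC=C(C)C)c(O[Si](C)(C)C(C)(C)C)cc(O[Si](C)(C)C(C)(C)C)c1C[C@H](c1ccc(OCOC)c(CC=C(C)C)c1OCOC)CO | intermediate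
18 | 4-[(2R)-2-[2,4-bis(methoxymethoxy)-3-prenylphenyl]-3-hydroxypropyl]-5-methoxy-6-prenylbenzene-1,3-diol | COc1c(CC=C(C)C)c(O)cc(O)c1C[C@H](c1ccc(OCOC)c(CC=C(C)C)c1OCOC)CO | intermediate
19 | (3R)-3-[2,4-bis(methoxymethoxy)-3-prenylphenyl]-5-methoxy-6-prenylchroman-7-ol | COc1c(CC=C(C)C)c(O)cc2c1C[C@H](c1ccc(OCOC)c(CC=C(C)C)c1OCOC)CO2 | intermediate
20 | licoricidin, (3R) | COc1c(CC=C(C)C)c(O)cc2c1C[C@H](c1ccc(O)c(CC=C(C)C)c1O)CO2 | target

## Summary

Total steps: 17. Longest linear sequence: 12 (steps 1–7, then 13–17).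

Steps most likely to fail, with fallbacks:

1. **Steps 7 and 13 (benzyl bromide 8 and its Evans alkylation).** The 2,4,6-trioxygenated benzyl bromide may ionise or polymerise before it is alkylated. Fallback: avoid the halide by condensing aldehyde 6 with acid 13 (Perkin) to the (E)-2,3-diarylacrylic acid. Set C3 by carboxylate-directed asymmetric hydrogenation (Ir spiro-phosphine-oxazoline or Ru-BINAP type), which should not reduce the isolated prenyl alkenes, then reduce with LiAlH4 to rejoin at 17.

2. **Step 10 (second lithiation of 11).** Deprotonation at the benzylic/allylic CH2 of the prenyl group may compete with ring metalation. Fallback: start the B ring from 2,4-dihydroxyphenylacetic acid. Protect with MOMCl, reduce with LiAlH4 to 2-[2,4-bis(methoxymethoxy)phenyl]ethanol, then run a single directed lithiation between the two OMOM groups and quench with prenyl bromide to reach 12.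

3. **Step 17 (acidic MOM removal).** Acid can cyclise the ortho-prenyl phenols to 2,2-dimethylchromans. Fallback: build the B ring with SEM ethers in place of MOM (they also direct lithiation), so the final deprotection uses fluoride (TBAF, DMPU, heat). The A-ring TBS groups would still be removed selectively at 0 °C in step 15.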